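**Retrosynthetic overview**
- The trans γ-lactone is closed last, onto C2, by SN2 attack of the C16 ester carbonyl on an activated (2R)-carbinol (inversion to 2S), followed by desilylation.
- The 14-membered carbocycle is closed before that at C1–C2 by intramolecular addition of a C17-boryl C1=C15 allyl unit to the C2 enal. This also creates the 15(17)-methylene; C14 steers C1 and the chair steers C2.
- The acyclic C20 chain comes from a C5 boron-armed formyl acrylate by three iterative catalyst-controlled vinylogous Mukaiyama aldols with the silyl dienol ether of prenal (bonds C13–C14, C9–C10, C5–C6; 14S, 10S, 6S), each new carbinol being capped in the same flask.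
- The C5 starter comes from tert-butyl acrylate and 2,2-dimethoxyacetaldehyde (Baylis–Hillman, then allylic borylation).
- Ring order: carbocycle first, lactone second.

Numbering: cembrane locants are used (ring C1–C14; C15 lactone α-carbon; C16 carboxyl; C17 exocyclic methylene; C2 carries the lactone oxygen). Bpin = 4,4,5,5-tetramethyl-1,3,2-dioxaborolan-2-yl.

Assumption: the (4R) oxazaborolidinone (from N-tosyl-D-tryptophan and PhBCl2) shields the re face of a bound enal so the dienol ether adds to the si face (S carbinol); the sense is checked by Mosher analysis of the first aldol adduct and the (4S) catalyst is used if it is opposite.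

**Route**

Step 1
Reactants: 1 tert-butyl acrylate; 2 2,2-dimethoxyacetaldehyde (60% aqueous solution)
Product: 3 tert-butyl 3-hydroxy-4,4-dimethoxy-2-methylidenebutanoate (racemic)
Conditions: DABCO (0.5 equiv), dioxane/H2O 1:1, rt, 48 h
Reagents that add atoms: none
Why: Morita–Baylis–Hillman reaction, in which DABCO adds to the acrylate and the resulting enolate attacks the activated α-alkoxy aldehyde; the carbinol centre is racemic and is erased in step 3.

Step 2
Reactants: 3 tert-butyl 3-hydroxy-4,4-dimethoxy-2-methylidenebutanoate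
Product: 4 tert-butyl 3-acetoxy-4,4-dimethoxy-2-methylidenebutanoate (racemic)
Conditions: Ac2O, pyridine, DMAP (cat.), CH2Cl2, 0 °C
Reagents that add atoms: acetic anhydride, CC(=O)OC(C)=O
Why: DMAP-catalysed O-acylation turns the allylic alcohol into a leaving group for the allylic borylation; no new stereocentre.

Step 3
Reactants: 4 tert-butyl 3-acetoxy-4,4-dimethoxy-2-methylidenebutanoate
Product: 6 tert-butyl (2E)-4-oxo-2-(Bpin-methyl)but-2-enoate, via boryl acetal 5 (not isolated)
Conditions: B2pin2, Pd2(dba)3 (2.5 mol%), DMSO, 50 °C; then 1 M HCl, THF, rt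
Reagents that add atoms: bis(pinacolato)diboron, CC1(C)OB(OC1(C)C)B1OC(C)(C)C(C)(C)O1; water, O
Why: Miyaura-type allylic borylation, in which zerovalent palladium ionises the acetate to a 2-carboalkoxy π-allyl complex and boron is delivered to the CH2 terminus, the trisubstituted alkene settling with the acetal carbon trans to the ester and cis to CH2B; dilute acid then hydrolyses the acetal while the deactivated allylboronate and the tert-butyl ester survive.

Step 4
Reactants: 7 3-methylbut-2-enal (prenal)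
Product: 8 tert-butyl(dimethyl){[(1E)-3-methylbuta-1,3-dien-1-yl]oxy}silane
Conditions: TBSOTf, Et3N, CH2Cl2, 0 °C → rt
Reagents that add atoms: tert-butyldimethylsilyl trifluoromethanesulfonate, CC(C)(C)[Si](C)(C)OS(=O)(=O)C(F)(F)F
Why: soft enolisation, i.e. O-silylation of the enal followed by γ-deprotonation by Et3N, gives the (E)-1-silyloxy diene that serves as the five-carbon extender unit.

Step 5
Reactants: 6 tert-butyl (2E)-4-oxo-2-(Bpin-methyl)but-2-enoate; 8 tert-butyl(dimethyl){[(1E)-3-methylbuta-1,3-dien-1-yl]oxy}silane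
Product: 10 tert-butyl (2E,4S,6E)-4-acetoxy-6-methyl-8-oxo-2-(Bpin-methyl)octa-2,6-dienoate, via hydroxy enal 9 (not isolated)
Conditions: (4R)-4-(1H-indol-3-ylmethyl)-2-phenyl-3-tosyl-1,3,2-oxazaborolidin-5-one (50 mol%), iPrOH (1.2 equiv), EtCN, −78 °C; then Ac2O, pyridine, DMAP (cat.), −78 → 0 °C
Reagents that add atoms: acetic anhydride, CC(=O)OC(C)=O
Why: catalytic asymmetric vinylogous Mukaiyama aldol reaction, in which the boron Lewis acid binds the aldehyde and the diene attacks its si face through the terminal CH2 to set C14 as S (C4 of this chain) and return an (E)-enal; isopropanol takes the silyl group, the 2-carboalkoxy allylboronate is inert at −78 °C, and the carbinol is acetylated in the same flask.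

Step 6
Reactants: 10 tert-butyl (2E,4S,6E)-4-acetoxy-6-methyl-8-oxo-2-(Bpin-methyl)octa-2,6-dienoate; 8 tert-butyl(dimethyl){[(1E)-3-methylbuta-1,3-dien-1-yl]oxy}silane
Product: 12 tert-butyl (2E,4S,6E,8S,10E)-4,8-diacetoxy-6,10-dimethyl-12-oxo-2-(Bpin-methyl)dodeca-2,6,10-trienoate, via hydroxy enal 11 (not isolated)
Conditions: (4R)-4-(1H-indol-3-ylmethyl)-2-phenyl-3-tosyl-1,3,2-oxazaborolidin-5-one (50 mol%), iPrOH (1.2 equiv), EtCN, −78 °C; then Ac2O, pyridine, DMAP (cat.), −78 → 0 °C
Reagents that add atoms: acetic anhydride, CC(=O)OC(C)=O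
Why: second vinylogous Mukaiyama aldol reaction on the new enal; the catalyst again directs si-face attack to set C10 as S (C8 of this chain), overriding the remote C14 centre, and the carbinol is acetylated in situ.

Step 7
Reactants: 12 tert-butyl (2E,4S,6E,8S,10E)-4,8-diacetoxy-6,10-dimethyl-12-oxo-2-(Bpin-methyl)dodeca-2,6,10-trienoate; 8 tert-butyl(dimethyl){[(1E)-3-methylbuta-1,3-dien-1-yl]oxy}silane
Product: 14 tert-butyl (2E,4S,6E,8S,10E,12S,14E)-4,8-diacetoxy-12-(tert-butyldimethylsilyloxy)-6,10,14-trimethyl-16-oxo-2-(Bpin-methyl)hexadeca-2,6,10,14-tetraenoate, via hydroxy enal 13 (not isolated)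
Conditions: (4R)-4-(1H-indol-3-ylmethyl)-2-phenyl-3-tosyl-1,3,2-oxazaborolidin-5-one (50 mol%), iPrOH (1.2 equiv), EtCN, −78 °C; then TBSCl, imidazole, DMF, −78 °C → rt
Reagents that add atoms: tert-butyldimethylsilyl chloride, CC(C)(C)[Si](C)(C)Cl
Why: third vinylogous Mukaiyama aldol reaction sets C6 as S (C12 of this chain) by the same catalyst control and delivers the C2 enal; the C6 hydroxyl, free in the target, is silylated in situ so that only the C2 hydroxyl is free in step 9.

Step 8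
Reactants: 14 tert-butyl (2E,4S,6E,8S,10E,12S,14E)-4,8-diacetoxy-12-(tert-butyldimethylsilyloxy)-6,10,14-trimethyl-16-oxo-2-(Bpin-methyl)hexadeca-2,6,10,14-tetraenoate
Product: 16 tert-butyl 2-[(1R,2R,3E,6S,7E,10S,11E,14S)-10,14-diacetoxy-6-(tert-butyldimethylsilyloxy)-2-hydroxy-4,8,12-trimethylcyclotetradeca-3,7,11-trien-1-yl]prop-2-enoate, via cyclic pinacol borate 15 (not isolated)
Conditions: toluene (0.002 M), BHT (5 mol%), 100 °C, 48–72 h; then aq. NaHCO3
Reagents that add atoms: none
Why: Proposed new method: the C17 allylboronate adds through C1 to the C2 enal in the closed chair transition state of allylboration, closing the 14-membered ring and forming the 15(17)-methylene. The boronate geometry (C14 cis to CH2B) puts C14 axial, so C1 and C2 emerge syn (2R, deliberately the C2 epimer, inverted in step 9). The aldehyde approaches C1 anti to the C13 chain with 14-H eclipsing the alkene (allylic 1,3-strain, acetoxy outside), which sets C1 from C14. The tert-butyl ester keeps the borate from lactonising with retention. Closest known reaction: thermal intermolecular addition of 3-substituted 2-alkoxycarbonyl allylboronates to aldehydes, here run intramolecularly at high dilution.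

Step 9
Reactants: 16 tert-butyl 2-[(1R,2R,3E,6S,7E,10S,11E,14S)-10,14-diacetoxy-6-(tert-butyldimethylsilyloxy)-2-hydroxy-4,8,12-trimethylcyclotetradeca-3,7,11-trien-1-yl]prop-2-enoate
Product: 18 (1S,2S,3E,6S,7E,10S,11E,14S)-10,14-diacetoxy-6-(tert-butyldimethylsilyloxy)cembra-3,7,11,15(17)-tetraen-16,2-olide, via allylic mesylate 17 (not isolated)
Conditions: Ms2O, 2,6-lutidine, CH2Cl2, −40 → 0 °C
Reagents that add atoms: none
Why: stereoinvertive lactonisation by neighbouring-group participation, in which the ester carbonyl oxygen displaces the allylic mesylate from the rear (5-exo-tet SN2) and the resulting tert-butoxy dioxolenium ion loses isobutylene; inversion at C2 (2R → 2S) turns the syn adduct into the trans-fused α-methylene γ-lactone.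

Step 10
Reactants: 18 (1S,2S,3E,6S,7E,10S,11E,14S)-10,14-diacetoxy-6-(tert-butyldimethylsilyloxy)cembra-3,7,11,15(17)-tetraen-16,2-olide
Product: 19 (1S,2S,3E,6S,7E,10S,11E,14S)-10,14-diacetoxy-6-hydroxycembra-3,7,11,15(17)-tetraen-16,2-olide (CNP0418981.1)
Conditions: HF·pyridine, pyridine, THF, 0 °C → rt
Reagents that add atoms: none
Why: fluoride-driven cleavage of the secondary silyl ether under buffered conditions that leave the two acetates, the allylic lactone and all stereocentres untouched.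

**Compound list**

1 | tert-butyl acrylate | C=CC(=O)OC(C)(C)C | starting material
2 | 2,2-dimethoxyacetaldehyde | COC(OC)C=O | starting material
3 | tert-butyl 3-hydroxy-4,4-dimethoxy-2-methylidenebutanoate (racemic) | C=C(C(O)C(OC)OC)C(=O)OC(C)(C)C | intermediate
4 | tert-butyl 3-acetoxy-4,4-dimethoxy-2-methylidenebutanoate (racemic) | C=C(C(OC(C)=O)C(OC)OC)C(=O)OC(C)(C)C | intermediate
5 | tert-butyl (2E)-4,4-dimethoxy-2-(Bpin-methyl)but-2-enoate | COC(OC)/C=C(\CB1OC(C)(C)C(C)(C)O1)C(=O)OC(C)(C)C | intermediate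
6 | tert-butyl (2E)-4-oxo-2-(Bpin-methyl)but-2-enoate | O=C/C=C(\CB1OC(C)(C)C(C)(C)O1)C(=O)OC(C)(C)C | intermediate
7 | 3-methylbut-2-enal (prenal) | CC(C)=CC=O | starting material
8 | tert-butyl(dimethyl){[(1E)-3-methylbuta-1,3-dien-1-yl]oxy}silane | C=C(C)/C=C/O[Si](C)(C)C(C)(C)C | intermediate
9 | tert-butyl (2E,4S,6E)-4-hydroxy-6-methyl-8-oxo-2-(Bpin-methyl)octa-2,6-dienoate | O=C/C=C(\C)C[C@H](O)/C=C(\CB1OC(C)(C)C(C)(C)O1)C(=O)OC(C)(C)C | intermediate
10 | tert-butyl (2E,4S,6E)-4-acetoxy-6-methyl-8-oxo-2-(Bpin-methyl)octa-2,6-dienoate | O=C/C=C(\C)C[C@H](OC(C)=O)/C=C(\CB1OC(C)(C)C(C)(C)O1)C(=O)OC(C)(C)C | intermediate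
11 | tert-butyl (2E,4S,6E,8S,10E)-4-acetoxy-8-hydroxy-6,10-dimethyl-12-oxo-2-(Bpin-methyl)dodeca-2,6,10-trienoate | O=C/C=C(\C)C[C@H](O)/C=C(\C)C[C@H](OC(C)=O)/C=C(\CB1OC(C)(C)C(C)(C)O1)C(=O)OC(C)(C)C | intermediate
12 | tert-butyl (2E,4S,6E,8S,10E)-4,8-diacetoxy-6,10-dimethyl-12-oxo-2-(Bpin-methyl)dodeca-2,6,10-trienoate | O=C/C=C(\C)C[C@H](OC(C)=O)/C=C(\C)C[C@H](OC(C)=O)/C=C(\CB1OC(C)(C)C(C)(C)O1)C(=O)OC(C)(C)C | intermediate
13 | tert-butyl (2E,4S,6E,8S,10E,12S,14E)-4,8-diacetoxy-12-hydroxy-6,10,14-trimethyl-16-oxo-2-(Bpin-methyl)hexadeca-2,6,10,14-tetraenoate | O=C/C=C(\C)C[C@H](O)/C=C(\C)C[C@H](OC(C)=O)/C=C(\C)C[C@H](OC(C)=O)/C=C(\CB1OC(C)(C)C(C)(C)O1)C(=O)OC(C)(C)C | intermediate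
14 | tert-butyl (2E,4S,6E,8S,10E,12S,14E)-4,8-diacetoxy-12-(tert-butyldimethylsilyloxy)-6,10,14-trimethyl-16-oxo-2-(Bpin-methyl)hexadeca-2,6,10,14-tetraenoate | O=C/C=C(\C)C[C@H](O[Si](C)(C)C(C)(C)C)/C=C(\C)C[C@H](OC(C)=O)/C=C(\C)C[C@H](OC(C)=O)/C=C(\CB1OC(C)(C)C(C)(C)O1)C(=O)OC(C)(C)C | intermediate
15 | 2-O-Bpin borate of 16 (1R,2R,6S,10S,14S) | C=C(C(=O)OC(C)(C)C)[C@@H]1[C@H](OB2OC(C)(C)C(C)(C)O2)/C=C(\C)C[C@H](O[Si](C)(C)C(C)(C)C)/C=C(\C)C[C@H](OC(C)=O)/C=C(\C)C[C@@H]1OC(C)=O | intermediate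
16 | tert-butyl 2-[(1R,2R,3E,6S,7E,10S,11E,14S)-10,14-diacetoxy-6-(tert-butyldimethylsilyloxy)-2-hydroxy-4,8,12-trimethylcyclotetradeca-3,7,11-trien-1-yl]prop-2-enoate | C=C(C(=O)OC(C)(C)C)[C@@H]1[C@H](O)/C=C(\C)C[C@H](O[Si](C)(C)C(C)(C)C)/C=C(\C)C[C@H](OC(C)=O)/C=C(\C)C[C@@H]1OC(C)=O | intermediate
17 | 2-O-methanesulfonate of 16 (spatial arrangement unchanged) | C=C(C(=O)OC(C)(C)C)[C@@H]1[C@H](OS(C)(=O)=O)/C=C(\C)C[C@H](O[Si](C)(C)C(C)(C)C)/C=C(\C)C[C@H](OC(C)=O)/C=C(\C)C[C@@H]1OC(C)=O | intermediate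
18 | (1S,2S,3E,6S,7E,10S,11E,14S)-10,14-diacetoxy-6-(tert-butyldimethylsilyloxy)cembra-3,7,11,15(17)-tetraen-16,2-olide | C=C1C(=O)O[C@H]2/C=C(\C)C[C@H](O[Si](C)(C)C(C)(C)C)/C=C(\C)C[C@H](OC(C)=O)/C=C(\C)C[C@H](OC(C)=O)[C@H]12 | intermediate
19 | (1S,2S,3E,6S,7E,10S,11E,14S)-10,14-diacetoxy-6-hydroxycembra-3,7,11,15(17)-tetraen-16,2-olide (CNP0418981.1) | C=C1C(=O)O[C@H]2/C=C(\C)C[C@H](O)/C=C(\C)C[C@H](OC(C)=O)/C=C(\C)C[C@H](OC(C)=O)[C@H]12 | target

**Step count and risks**

Total step count: 10. Longest linear sequence: 9 (steps 1, 2, 3, 5, 6, 7, 8, 9, 10); step 4 is the side branch.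

Step 8 is the most likely to fail. The boronate is a sluggish nucleophile, so closure of the 14-membered ring at 100 °C may lose to oligomerisation or to 1,4-loss of boron and the C14 acetate (giving a diene). The C1 facial selectivity from C14 is also a prediction, not precedent. The fallback sets out from 14: KHF2 in MeOH/H2O converts the pinacol boronate into the potassium trifluoroborate F1. BF3·OEt2 in CH2Cl2 at −78 °C under high dilution strips fluoride to give the allyldifluoroborane F2, which is far more reactive and cyclises cold through the same chair to the O-difluoroboryl ether F3. NaHCO3 work-up returns to the route at 16.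

Step 9 is the second risk. The allylic mesylate may ionise (loss of stereochemical fidelity, elimination to a diene), or the C14 acetate carbonyl may compete as the internal nucleophile. The fallback sets out from 16 and makes the carboxylate, not the ester, the nucleophile. TMSOTf and 2,6-lutidine in CH2Cl2, then pH 7 buffer, remove the tert-butyl group to give the hydroxy acid F4, which is used at once. PPh3 and DIAD in THF at 0 °C then close the lactone by Mitsunobu SN2 with inversion at C2, returning at 18.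

Step 5 is the third risk, and stands for steps 6 and 7 as well. The oxazaborolidinone-catalysed vinylogous aldol may give modest enantioselectivity or conjugate addition with the doubly activated aldehyde 6. The fallback sets out from 6 and changes the nucleophile and the activation mode. The amide-derived dienolate 4-[1-(tert-butyldimethylsilyloxy)-3-methylbuta-1,3-dien-1-yl]morpholine is added under SiCl4 with 5 mol% of the chiral bisphosphoramide N,N′-bis[(11bS)-3,5-dimethyl-4-oxido-3,5-dihydro-4H-dinaphtho[2,1-d:1′,2′-f][1,3,2]diazaphosphepin-4-yl]-N,N′-dimethylpentane-1,5-diamine (or its enantiomer, whichever gives 4S) and iPr2NEt in CH2Cl2 at −72 °C. This gives the hydroxy amide F5; Ac2O and pyridine give the acetoxy amide F6; Cp2Zr(H)Cl in THF reduces the morpholine amide to the aldehyde and returns to the route at 10.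

**Further compounds**

F1 | step 8 | potassium trifluoroborate corresponding to 14 | O=C/C=C(\C)C[C@H](O[Si](C)(C)C(C)(C)C)/C=C(\C)C[C@H](OC(C)=O)/C=C(\C)C[C@H](OC(C)=O)/C=C(\C[B-](F)(F)F)C(=O)OC(C)(C)C.[K+]
F2 | step 8 | allyldifluoroborane corresponding to 14 | O=C/C=C(\C)C[C@H](O[Si](C)(C)C(C)(C)C)/C=C(\C)C[C@H](OC(C)=O)/C=C(\C)C[C@H](OC(C)=O)/C=C(\CB(F)F)C(=O)OC(C)(C)C
F3 | step 8 | 2-O-difluoroboryl ether of 16 | C=C(C(=O)OC(C)(C)C)[C@@H]1[C@H](OB(F)F)/C=C(\C)C[C@H](O[Si](C)(C)C(C)(C)C)/C=C(\C)C[C@H](OC(C)=O)/C=C(\C)C[C@@H]1OC(C)=O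
F4 | step 9 | 2-[(1R,2R,3E,6S,7E,10S,11E,14S)-10,14-diacetoxy-6-(tert-butyldimethylsilyloxy)-2-hydroxy-4,8,12-trimethylcyclotetradeca-3,7,11-trien-1-yl]prop-2-enoic acid | C=C(C(=O)O)[C@@H]1[C@H](O)/C=C(\C)C[C@H](O[Si](C)(C)C(C)(C)C)/C=C(\C)C[C@H](OC(C)=O)/C=C(\C)C[C@@H]1OC(C)=O
F5 | step 5 | tert-butyl (2E,4S,6E)-4-hydroxy-6-methyl-8-(morpholin-4-yl)-8-oxo-2-(Bpin-methyl)octa-2,6-dienoate | O=C(/C=C(\C)C[C@H](O)/C=C(\CB1OC(C)(C)C(C)(C)O1)C(=O)OC(C)(C)C)N1CCOCC1
F6 | step 5 | tert-butyl (2E,4S,6E)-4-acetoxy-6-methyl-8-(morpholin-4-yl)-8-oxo-2-(Bpin-methyl)octa-2,6-dienoate | O=C(/C=C(\C)C[C@H](OC(C)=O)/C=C(\CB1OC(C)(C)C(C)(C)O1)C(=O)OC(C)(C)C)N1CCOCC1
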